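**Strategy.** The cyclohexane ring is numbered C1 (alkylidene carbon), C2 (the CH carrying the hydroxypropyl arm), C3 (quaternary), C4 (CHMe), C5, C6. Everything rests on excising C2: this leaves a cyclopentanone in which the carbonyl carbon C1 is bonded directly to the quaternary carbon C3. The key step puts C2 back as a one-carbon ring expansion: dibromomethyllithium adds to C1, bromine–lithium exchange gives a β-oxido carbenoid, C3 migrates with retention, and the enolate, regiodefined between C1 and C2, is alkylated with the protected arm in the same flask. It exploits C2 lying between C1 and the quaternary C3, the better migrating carbon. The cyclopentanone comes from (R)-pulegone, whose ring is first contracted, and farnesyl chloride.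

Key step: step 6

Assumption: the Z geometry of the exocyclic enal (formyl group on the side of C2) is taken to be the thermodynamically preferred one, so that any E isomer formed in step 8 can be equilibrated instead of separated.

Step 1
Reactants: 1 (R)-(+)-pulegone
Product: 3 methyl (2R)-2-methyl-5-(propan-2-ylidene)cyclopentane-1-carboxylate (methyl pulegenate; both C1 epimers), via pulegone dibromide 2 (not isolated)
Conditions: Br2, NaHCO3, Et2O, −10 °C; then NaOMe, MeOH, reflux
Reagents that add atoms: sodium methoxide, C[O-].[Na+]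
Why: Favorskii rearrangement, in which bromine adds to the electron-rich tetrasubstituted enone double bond and methoxide converts the dibromo ketone through a cyclopropanone into the ring-contracted ester while the second bromide is lost to regenerate the isopropylidene group; the methyl-bearing centre of 1 is not involved.

Step 2
Reactants: 3 methyl pulegenate
Product: 4 methyl (2R)-2-methyl-5-oxocyclopentane-1-carboxylate
Conditions: O3, CH2Cl2/MeOH, −78 °C; then Me2S, −78 °C to rt
Reagents that add atoms: ozone, [O-][O+]=O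
Why: Ozonolysis with reductive work-up cleaves the only double bond to the ring ketone and acetone, and the C1 epimers converge because C1 of the β-keto ester is enolisable.

Step 3
Reactants: 4 methyl (2R)-2-methyl-5-oxocyclopentane-1-carboxylate
Product: 7 (3R)-3-methyl-2-methylidenecyclopentan-1-one, via β-keto acid 5 (not isolated), via Mannich acid 6 (not isolated)
Conditions: LiOH, THF/H2O, 0 °C; then AcOH to pH 5, 37% aq. CH2O, Et2NH, 0 °C to rt; used at once as a cold solution
Reagents that add atoms: formaldehyde, C=O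
Why: Saponification followed by a decarboxylative Mannich methylenation, in which the β-keto acid is aminomethylated at its doubly activated carbon and the resulting β-amino acid loses CO2 and the amine in one fragmentation, which places the methylene group at C2 only and leaves the non-acidic C3 centre untouched.

Step 4
Reactants: 8 (2E,6E)-farnesyl chloride; 7 (3R)-3-methyl-2-methylidenecyclopentan-1-one
Product: 11 (2R,3R)-2,3-dimethyl-2-[(3E,7E)-4,8,12-trimethyltrideca-3,7,11-trien-1-yl]cyclopentan-1-one, via farnesylbarium chloride 9 (not isolated), via barium enolate 10 (not isolated)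
Conditions: BaI2, LiC12H10 (lithium biphenylide), THF, rt; then 8, −78 °C; then 7, −78 °C; then MeI, DMPU, −78 to −20 °C
Reagents that add atoms: iodomethane, CI
Why: Conjugate addition of an allylbarium reagent followed by enolate alkylation: the allylic barium species, formed at −78 °C without loss of alkene geometry, should react through its unsubstituted α-carbon at the exocyclic methylene of 7, and the regiodefined enolate is methylated on the face opposite the C3 methyl group, which sets the quaternary C2 centre (R) with its methyl trans to the C3 methyl.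

Step 5
Reactants: 12 3-[(tert-butyldimethylsilyl)oxy]propan-1-ol
Product: 13 3-[(tert-butyldimethylsilyl)oxy]propyl trifluoromethanesulfonate
Conditions: Tf2O, 2,6-lutidine, CH2Cl2, −78 °C; used at once
Reagents that add atoms: trifluoromethanesulfonic anhydride, O=S(=O)(OS(=O)(=O)C(F)(F)F)C(F)(F)F
Why: O-Sulfonylation of the primary alcohol with a hindered pyridine base gives an alkylating agent reactive enough for a hindered lithium enolate at low temperature.

Step 6
Reactants: 11 (2R,3R)-2,3-dimethyl-2-[(3E,7E)-4,8,12-trimethyltrideca-3,7,11-trien-1-yl]cyclopentan-1-one; 13 3-[(tert-butyldimethylsilyl)oxy]propyl trifluoromethanesulfonate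
Product: 17 (2S,3R,4R)-2-{3-[(tert-butyldimethylsilyl)oxy]propyl}-3,4-dimethyl-3-[(3E,7E)-4,8,12-trimethyltrideca-3,7,11-trien-1-yl]cyclohexan-1-one, via lithium dibromomethyl alkoxide 14 (not isolated), via β-oxido carbenoid 15 (not isolated), via ring-expanded lithium enolate 16 (not isolated)
Conditions: CH2Br2, LiTMP (lithium 2,2,6,6-tetramethylpiperidide, C9H18NLi), THF, −78 °C; then n-BuLi, −78 to −20 °C; then 13, THF, −78 to 0 °C
Reagents that add atoms: dibromomethane, BrCBr
Why: Dibromomethyllithium adds to the ketone of 11, bromine–lithium exchange on alkoxide 14 gives carbenoid 15, and the ring bond to the quaternary carbon shifts to the carbenoid carbon with loss of bromide, so that the cyclopentane becomes a cyclohexane and enolate 16 is formed with its double bond fixed between C1 and the inserted C2. The closest known reaction type is the β-oxido carbenoid (Tiffeneau–Demjanov-type) ring enlargement of cycloalkanones with dihalomethyllithium, here combined with alkylation of the regiospecific enolate in the same flask. No ring is closed by cyclisation: the six-membered ring arises by 1,2-shift of the quaternary carbon (C2 of 11, C3 of 17) from the carbonyl carbon to the new carbon, a ring enlargement by one atom. The migrating carbon keeps its configuration, so the two centres of 11 are carried over unchanged, and the new C2 centre is set by axial attack of 13 on the enolate face opposite the pseudoaxial homofarnesyl chain at C3 (both methyl groups pseudoequatorial), which places the arm trans to that chain. The step needs migration of the quaternary carbon in preference to the ring CH2 and C- over O-alkylation; the first is secured by the higher migratory aptitude of the more substituted carbon in carbenoid rearrangements, the second by the lithium counter-ion in THF without polar cosolvent.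

Step 7
Reactants: 17 (2S,3R,4R)-2-{3-[(tert-butyldimethylsilyl)oxy]propyl}-3,4-dimethyl-3-[(3E,7E)-4,8,12-trimethyltrideca-3,7,11-trien-1-yl]cyclohexan-1-one
Product: 18 (2S,3R,4R)-2-{3-[(tert-butyldimethylsilyl)oxy]propyl}-3,4-dimethyl-1-(prop-1-en-2-yl)-3-[(3E,7E)-4,8,12-trimethyltrideca-3,7,11-trien-1-yl]cyclohexan-1-ol (C1 configuration not controlled)
Conditions: isopropenylmagnesium bromide, LaCl3·2LiCl, THF, 0 °C; aq. NH4Cl
Reagents that add atoms: isopropenylmagnesium bromide, C=C(C)[Mg]Br
Why: Grignard 1,2-addition to the hindered ketone, with the lanthanum salt suppressing enolisation so that C2 is not epimerised; the configuration of the new carbinol centre is immaterial because that carbon becomes sp2 in step 8.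

Step 8
Reactants: 18 tertiary allylic alcohol
Product: 21 (2Z)-2-[(2S,3R,4R)-2-{3-[(tert-butyldimethylsilyl)oxy]propyl}-3,4-dimethyl-3-[(3E,7E)-4,8,12-trimethyltrideca-3,7,11-trien-1-yl]cyclohexylidene]propanal, via tertiary chromate ester 19 (not isolated), via primary allylic chromate ester 20 (not isolated)
Conditions: [C5H5NH][CrO3Cl] (pyridinium chlorochromate), NaOAc, 4 Å molecular sieves, CH2Cl2, rt
Reagents that add atoms: pyridinium chlorochromate, [O-][Cr](=O)(=O)Cl.c1cc[nH+]cc1
Why: Babler–Dauben oxidative transposition, in which chromate ester 19 undergoes a [3,3] shift to 20 and is then oxidised to the enal; the tetrasubstituted alkene is expected to settle in the less strained Z geometry, with the small formyl group rather than the methyl group next to the congested C2, whose arm stays axial.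

Step 9
Reactants: 21 silyl-protected enal
Product: 22 (2Z)-2-[(2S,3R,4R)-2-(3-hydroxypropyl)-3,4-dimethyl-3-[(3E,7E)-4,8,12-trimethyltrideca-3,7,11-trien-1-yl]cyclohexylidene]propanal (CNP0167080.1)
Conditions: HF·pyridine, pyridine, THF, 0 °C
Reagents that add atoms: none
Why: Fluoride cleaves the primary silyl ether under buffered, non-basic conditions that should leave the enal geometry, the C2 centre and the trisubstituted alkenes untouched.

**Compound list**

1 | (5R)-5-methyl-2-(propan-2-ylidene)cyclohexan-1-one, (R)-(+)-pulegone | C[C@@H]1CCC(=C(C)C)C(=O)C1 | starting material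
2 | (5R)-2-bromo-2-(2-bromopropan-2-yl)-5-methylcyclohexan-1-one, pulegone dibromide (C2 epimers) | C[C@@H]1CCC(Br)(C(C)(C)Br)C(=O)C1 | intermediate
3 | methyl (2R)-2-methyl-5-(propan-2-ylidene)cyclopentane-1-carboxylate, methyl pulegenate (both C1 epimers) | COC(=O)C1[C@H](C)CCC1=C(C)C | intermediate
4 | methyl (2R)-2-methyl-5-oxocyclopentane-1-carboxylate (C1 enolisable) | COC(=O)C1[C@H](C)CCC1=O | intermediate
5 | (2R)-2-methyl-5-oxocyclopentane-1-carboxylic acid | OC(=O)C1[C@H](C)CCC1=O | intermediate
6 | (2R)-1-[(diethylamino)methyl]-2-methyl-5-oxocyclopentane-1-carboxylic acid (C1 configuration immaterial) | CCN(CC)CC1(C(O)=O)[C@H](C)CCC1=O | intermediate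
7 | (3R)-3-methyl-2-methylidenecyclopentan-1-one | C=C1[C@H](C)CCC1=O | intermediate
8 | (2E,6E)-1-chloro-3,7,11-trimethyldodeca-2,6,10-triene, (E,E)-farnesyl chloride | CC(C)=CCC/C(C)=C/CC/C(C)=C/CCl | starting material
9 | [(2E,6E)-3,7,11-trimethyldodeca-2,6,10-trien-1-yl]barium chloride | CC(C)=CCC/C(C)=C/CC/C(C)=C/C[Ba]Cl | intermediate
10 | chlorobarium (3R)-3-methyl-2-[(3E,7E)-4,8,12-trimethyltrideca-3,7,11-trien-1-yl]cyclopent-1-en-1-olate | CC(C)=CCC/C(C)=C/CC/C(C)=C/CCC1=C(O[Ba]Cl)CC[C@H]1C | intermediate
11 | (2R,3R)-2,3-dimethyl-2-[(3E,7E)-4,8,12-trimethyltrideca-3,7,11-trien-1-yl]cyclopentan-1-one | CC(C)=CCC/C(C)=C/CC/C(C)=C/CC[C@]1(C)[C@H](C)CCC1=O | intermediate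
12 | 3-[(tert-butyldimethylsilyl)oxy]propan-1-ol | CC(C)(C)[Si](C)(C)OCCCO | starting material
13 | 3-[(tert-butyldimethylsilyl)oxy]propyl trifluoromethanesulfonate | CC(C)(C)[Si](C)(C)OCCCOS(=O)(=O)C(F)(F)F | intermediate
14 | lithium (2R,3R)-1-(dibromomethyl)-2,3-dimethyl-2-[(3E,7E)-4,8,12-trimethyltrideca-3,7,11-trien-1-yl]cyclopentan-1-olate (C1 epimers) | CC(C)=CCC/C(C)=C/CC/C(C)=C/CC[C@]1(C)[C@H](C)CCC1(O[Li])C(Br)Br | intermediate
15 | lithium (2R,3R)-1-[bromo(lithio)methyl]-2,3-dimethyl-2-[(3E,7E)-4,8,12-trimethyltrideca-3,7,11-trien-1-yl]cyclopentan-1-olate, the β-oxido carbenoid | CC(C)=CCC/C(C)=C/CC/C(C)=C/CC[C@]1(C)[C@H](C)CCC1(O[Li])C([Li])Br | intermediate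
16 | lithium (3R,4R)-3,4-dimethyl-3-[(3E,7E)-4,8,12-trimethyltrideca-3,7,11-trien-1-yl]cyclohex-1-en-1-olate | CC(C)=CCC/C(C)=C/CC/C(C)=C/CC[C@]1(C)[C@H](C)CCC(O[Li])=C1 | intermediate
17 | (2S,3R,4R)-2-{3-[(tert-butyldimethylsilyl)oxy]propyl}-3,4-dimethyl-3-[(3E,7E)-4,8,12-trimethyltrideca-3,7,11-trien-1-yl]cyclohexan-1-one | CC(C)=CCC/C(C)=C/CC/C(C)=C/CC[C@]1(C)[C@H](C)CCC(=O)[C@H]1CCCO[Si](C)(C)C(C)(C)C | intermediate
18 | (2S,3R,4R)-2-{3-[(tert-butyldimethylsilyl)oxy]propyl}-3,4-dimethyl-1-(prop-1-en-2-yl)-3-[(3E,7E)-4,8,12-trimethyltrideca-3,7,11-trien-1-yl]cyclohexan-1-ol (C1 not controlled) | CC(C)=CCC/C(C)=C/CC/C(C)=C/CC[C@]1(C)[C@H](C)CCC(O)(C(C)=C)[C@H]1CCCO[Si](C)(C)C(C)(C)C | intermediate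
19 | chlorochromate ester of 18 at the tertiary oxygen | CC(C)=CCC/C(C)=C/CC/C(C)=C/CC[C@]1(C)[C@H](C)CCC(O[Cr](=O)(=O)Cl)(C(C)=C)[C@H]1CCCO[Si](C)(C)C(C)(C)C | intermediate
20 | (2Z)-2-[(2S,3R,4R)-2-{3-[(tert-butyldimethylsilyl)oxy]propyl}-3,4-dimethyl-3-[(3E,7E)-4,8,12-trimethyltrideca-3,7,11-trien-1-yl]cyclohexylidene]propyl chlorochromate | CC(C)=CCC/C(C)=C/CC/C(C)=C/CC[C@]1(C)[C@H](C)CC/C(=C(\C)CO[Cr](=O)(=O)Cl)[C@H]1CCCO[Si](C)(C)C(C)(C)C | intermediate
21 | (2Z)-2-[(2S,3R,4R)-2-{3-[(tert-butyldimethylsilyl)oxy]propyl}-3,4-dimethyl-3-[(3E,7E)-4,8,12-trimethyltrideca-3,7,11-trien-1-yl]cyclohexylidene]propanal | CC(C)=CCC/C(C)=C/CC/C(C)=C/CC[C@]1(C)[C@H](C)CC/C(=C(\C)C=O)[C@H]1CCCO[Si](C)(C)C(C)(C)C | intermediate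
22 | (2Z)-2-[(2S,3R,4R)-2-(3-hydroxypropyl)-3,4-dimethyl-3-[(3E,7E)-4,8,12-trimethyltrideca-3,7,11-trien-1-yl]cyclohexylidene]propanal | CC(C)=CCC/C(C)=C/CC/C(C)=C/CC[C@]1(C)[C@H](C)CC/C(=C(\C)C=O)[C@H]1CCCO | target

**Step count.** Total: 9 steps. Longest linear sequence: 8 steps (steps 1–4 and 6–9; step 5 prepares the triflate).

**Steps most likely to fail**

Step 4. What may go wrong: the allylbarium reagent may add to the carbonyl group or deprotonate the enone instead of adding to the methylene carbon, the enone may dimerise before it reacts, and the alkene geometry may erode if the reagent warms. The fallback sets out from 4 and comes back at 11. Methylation of 4 (K2CO3, MeI, acetone), with the methyl group entering trans to the ring methyl, would give methyl (1R,2R)-1,2-dimethyl-5-oxocyclopentane-1-carboxylate F1. LiAlH4 would reduce it to (2S,3R)-2-(hydroxymethyl)-2,3-dimethylcyclopentan-1-ol F2, and Swern oxidation would give (1S,2R)-1,2-dimethyl-5-oxocyclopentane-1-carbaldehyde F3. One equivalent of Ph3P=CH2 at low temperature would olefinate the aldehyde only, to (2R,3R)-2-ethenyl-2,3-dimethylcyclopentan-1-one F4. In parallel, geranyl bromide would alkylate lithiated 1-(trimethylsilyl)propyne to [(5E)-6,10-dimethylundeca-5,9-dien-1-yn-1-yl]trimethylsilane F5, K2CO3 in methanol would give (5E)-6,10-dimethylundeca-5,9-dien-1-yne F6, and Cp2ZrCl2-catalysed methylalumination with Me3Al followed by I2 would give (1E,5E)-1-iodo-2,6,10-trimethylundeca-1,5,9-triene F7. Hydroboration of F4 with 9-BBN to (2R,3R)-2-[2-(9-borabicyclo[3.3.1]nonan-9-yl)ethyl]-2,3-dimethylcyclopentan-1-one F8 and B-alkyl Suzuki–Miyaura coupling with F7 (Pd(dppf)Cl2, Ph3As, Cs2CO3, DMF/H2O) would then deliver 11.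

Step 6. What may go wrong: migration of the ring CH2 instead of the quaternary carbon, collapse of the bromo alkoxide to an epoxide before the exchange, and proton transfer or O-alkylation when the hindered enolate meets the triflate. The fallback sets out from 11 and comes back at 17. tert-Butyl[4,4-bis(phenylselanyl)butoxy]dimethylsilane F9 (from commercial 4-[(tert-butyldimethylsilyl)oxy]butanal, PhSeH and ZnCl2) would be cleaved with n-BuLi to the α-selenoalkyllithium. Its addition to 11 would give the β-hydroxy selenide (2R,3R)-1-{4-[(tert-butyldimethylsilyl)oxy]-1-(phenylselanyl)butyl}-2,3-dimethyl-2-[(3E,7E)-4,8,12-trimethyltrideca-3,7,11-trien-1-yl]cyclopentan-1-ol F10. Activation of selenium with dichlorocarbene (CHCl3, TlOEt) would trigger the selenium-mediated semipinacol ring enlargement, again with migration of the more substituted carbon, and should give 17 together with its C2 epimer, from which it is separated.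

Step 8. What may go wrong: slow chromate ester formation at the crowded tertiary alcohol, acid-induced dehydration to dienes, and incomplete control of the alkene geometry. The fallback sets out from 18 and comes back at 21. Catalytic Ph3SiOReO3 in Et2O at low temperature would effect the non-oxidative 1,3-transposition to the primary allylic alcohol (2Z)-2-[(2S,3R,4R)-2-{3-[(tert-butyldimethylsilyl)oxy]propyl}-3,4-dimethyl-3-[(3E,7E)-4,8,12-trimethyltrideca-3,7,11-trien-1-yl]cyclohexylidene]propan-1-ol F11, and MnO2 in CH2Cl2 would oxidise it to 21. A geometric mixture would be equilibrated at the aldehyde stage with a trace of I2.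

**Further compounds**

F1 | step 4 | methyl (1R,2R)-1,2-dimethyl-5-oxocyclopentane-1-carboxylate | COC(=O)[C@]1(C)[C@H](C)CCC1=O
F2 | step 4 | (2S,3R)-2-(hydroxymethyl)-2,3-dimethylcyclopentan-1-ol (C1 epimers) | OC[C@]1(C)[C@H](C)CCC1O
F3 | step 4 | (1S,2R)-1,2-dimethyl-5-oxocyclopentane-1-carbaldehyde | O=C[C@]1(C)[C@H](C)CCC1=O
F4 | step 4 | (2R,3R)-2-ethenyl-2,3-dimethylcyclopentan-1-one | C=C[C@]1(C)[C@H](C)CCC1=O
F5 | step 4 | [(5E)-6,10-dimethylundeca-5,9-dien-1-yn-1-yl]trimethylsilane | CC(C)=CCC/C(C)=C/CCC#C[Si](C)(C)C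
F6 | step 4 | (5E)-6,10-dimethylundeca-5,9-dien-1-yne | CC(C)=CCC/C(C)=C/CCC#C
F7 | step 4 | (1E,5E)-1-iodo-2,6,10-trimethylundeca-1,5,9-triene | CC(C)=CCC/C(C)=C/CC/C(C)=C/I
F8 | step 4 | (2R,3R)-2-[2-(9-borabicyclo[3.3.1]nonan-9-yl)ethyl]-2,3-dimethylcyclopentan-1-one | B1(CC[C@]2(C)[C@H](C)CCC2=O)C3CCCC1CCC3
F9 | step 6 | tert-butyl[4,4-bis(phenylselanyl)butoxy]dimethylsilane | CC(C)(C)[Si](C)(C)OCCCC([Se]c1ccccc1)[Se]c1ccccc1
F10 | step 6 | (2R,3R)-1-{4-[(tert-butyldimethylsilyl)oxy]-1-(phenylselanyl)butyl}-2,3-dimethyl-2-[(3E,7E)-4,8,12-trimethyltrideca-3,7,11-trien-1-yl]cyclopentan-1-ol (diastereomers) | CC(C)=CCC/C(C)=C/CC/C(C)=C/CC[C@]1(C)[C@H](C)CCC1(O)C(CCCO[Si](C)(C)C(C)(C)C)[Se]c1ccccc1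
F11 | step 8 | (2Z)-2-[(2S,3R,4R)-2-{3-[(tert-butyldimethylsilyl)oxy]propyl}-3,4-dimethyl-3-[(3E,7E)-4,8,12-trimethyltrideca-3,7,11-trien-1-yl]cyclohexylidene]propan-1-ol | CC(C)=CCC/C(C)=C/CC/C(C)=C/CC[C@]1(C)[C@H](C)CC/C(=C(\C)CO)[C@H]1CCCO[Si](C)(C)C(C)(C)C
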